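**Plan**

- Retrosynthesis: all benzyl ethers and a bromine cap on C8 of the top unit are cut first; then C4(top unit)–C8(second unit); then, in one operation, C4(second unit)–C8(third unit) together with the aryl ether bond O1–C8a that closes ring C of the second unit; then C4(third unit)–C8(bottom unit); last, in the open-chain second unit, C4–C4a (aryllithium + aldehyde) and C2–C3 (glycolate aldol).
- Forward: a galloylated epigallocatechin C4 electrophile and benzylated epicatechin give the lower dimer; an open-chain 1-(2-fluoro-4,6-dibenzyloxyphenyl)-3-arylpropane-1,2,3-triol derivative is built separately; the key step closes ring C of the second unit and joins it to the dimer; a bromine-capped epigallocatechin electrophile is added on top; hydrogenolysis ends the route.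
- Enabling feature: in ring A of the second unit C8a is ortho to C4a, so a carbocation at C4 (stabilised by the oxygens on C5 and C7) places positive charge on C8a. With fluorine on C8a, the C2 oxygen (the future O1) can close the six-membered ring C by ipso substitution, and the resulting flavan-4-yl cation is the electrophile for the interflavan bond.
- Stereochemistry: the top, third and bottom units come from (−)-epigallocatechin and (−)-epicatechin; C2 and C3 of the second unit come from an Evans syn-glycolate aldol and are kept because ring closure occurs at the aryl carbon; every C4 centre is set by attack trans to the C3 oxygen substituent (4β); C4 of the open-chain precursor is a mixture of epimers that converges in the key step.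

Key step: step 13

Assumption: compounds 1, 3, 6, 9, 11, 12 and 15 are taken as commercial, and C4 of the open-chain unit is carried as both epimers because it becomes planar in the key step.

**Route**

Step 1
Reactants: 1 (−)-epigallocatechin
Product: 2 5,7,3',4',5'-penta-O-benzyl-(−)-epigallocatechin
Conditions: BnBr (5.5 equiv), K2CO3, DMF, 0 °C to rt, argon
Reagents that add atoms: benzyl bromide, BrCc1ccccc1
Why: Williamson ether synthesis in which K2CO3 deprotonates only the five phenols, so the secondary 3-OH stays free and the C2 and C3 centres of the chiral pool are untouched.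

Step 2
Reactants: 2 5,7,3',4',5'-penta-O-benzyl-(−)-epigallocatechin; 3 3,4,5-tris(benzyloxy)benzoic acid
Product: 4 5,7,3',4',5'-penta-O-benzyl-(−)-epigallocatechin 3-O-[3,4,5-tris(benzyloxy)benzoate]
Conditions: N,N'-dicyclohexylcarbodiimide, DMAP (cat.), CH2Cl2, rt
Reagents that add atoms: none
Why: Steglich esterification acylates the only free hydroxyl (the axial 3-OH) and fixes the gallate on the future third unit without touching a stereocentre.

Step 3
Reactants: 4 5,7,3',4',5'-penta-O-benzyl-(−)-epigallocatechin 3-O-[3,4,5-tris(benzyloxy)benzoate]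
Product: 5 4β-(2-ethoxyethoxy) derivative of 4
Conditions: DDQ (2 equiv), EtOCH2CH2OH (5 equiv), CH2Cl2, rt
Reagents that add atoms: 2-ethoxyethanol, CCOCCO
Why: DDQ oxidative benzylic etherification, in which hydride is taken from C4 (activated by the ring A oxygens) and the alcohol adds trans to the 3-acyloxy group; the C4 configuration is of no consequence later.

Step 4
Reactants: 6 (−)-epicatechin
Product: 7 5,7,3',4'-tetra-O-benzyl-(−)-epicatechin
Conditions: BnBr (4.4 equiv), K2CO3, DMF, 0 °C to rt, argon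
Reagents that add atoms: benzyl bromide, BrCc1ccccc1
Why: Williamson ether synthesis selective for the four phenols, as in step 1.

Step 5
Reactants: 5 4β-(2-ethoxyethoxy) derivative of 4; 7 5,7,3',4'-tetra-O-benzyl-(−)-epicatechin
Product: 8 lower dimer (octa-O-benzyl-epigallocatechin 3-O-gallate)-(4β→8)-(5,7,3',4'-tetra-O-benzyl-epicatechin)
Conditions: 7 (4 equiv), TMSOTf (0.2 equiv), CH2Cl2, −78 °C; Et3N quench
Reagents that add atoms: none
Why: Lewis-acid Friedel–Crafts interflavan coupling in which ionisation at C4 of 5 is followed by attack of C8 of the excess nucleophile 7 trans to the 3-galloyloxy group (steric and neighbouring-group control), which should set the 4β bond.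

Step 6
Reactants: 9 1,3,5-trifluorobenzene
Product: 10 1,3-bis(benzyloxy)-5-fluorobenzene
Conditions: BnONa (2.1 equiv) in BnOH, NMP, 80 °C
Reagents that add atoms: sodium benzyloxide, [Na+].[O-]Cc1ccccc1
Why: Twofold SNAr of fluoride by benzyloxide, with the third fluorine expected to be retained under stoichiometric control because each alkoxy group introduced slows the next substitution.

Step 7
Reactants: 11 (S)-4-benzyl-1,3-oxazolidin-2-one; 12 (benzyloxy)acetyl chloride
Product: 14 (S)-4-benzyl-3-[(benzyloxy)acetyl]-1,3-oxazolidin-2-one, via N-lithio oxazolidinone 13 (not isolated)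
Conditions: nBuLi (1.0 equiv), THF, −78 °C; then 12, −78 to 0 °C
Reagents that add atoms: none
Why: N-acylation of the lithiated auxiliary by the acid chloride, the standard loading of an Evans oxazolidinone.

Step 8
Reactants: 14 (S)-4-benzyl-3-[(benzyloxy)acetyl]-1,3-oxazolidin-2-one; 15 3,4,5-tris(benzyloxy)benzaldehyde
Product: 18 (4S)-4-benzyl-3-{(2S,3R)-2-(benzyloxy)-3-hydroxy-3-[3,4,5-tris(benzyloxy)phenyl]propanoyl}-1,3-oxazolidin-2-one, via boron enolate 16 (not isolated), via boron aldolate 17 (not isolated)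
Conditions: Bu2BOTf (1.1 equiv), Et3N (1.3 equiv), CH2Cl2, −78 to 0 °C; 15, −78 to 0 °C; then pH 7 buffer, MeOH, H2O2, 0 °C
Reagents that add atoms: none
Why: Evans syn-glycolate aldol in which the Z-boron enolate reacts through a chair Zimmerman–Traxler transition state on the face away from the auxiliary benzyl group, setting the future C3 (2S here) and C2 (3R here) of the second unit in a syn relation.

Step 9
Reactants: 18 aldol adduct
Product: 19 3-O-triethylsilyl ether of 18
Conditions: TESOTf (1.2 equiv), 2,6-lutidine, CH2Cl2, −78 to 0 °C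
Reagents that add atoms: triethylsilyl trifluoromethanesulfonate, CC[Si](CC)(CC)OS(=O)(=O)C(F)(F)F
Why: Silylation of the secondary benzylic alcohol, which protects the future O1 and installs the silicon that later takes up fluoride.

Step 10
Reactants: 19 3-O-triethylsilyl ether of 18
Product: 20 (2R,3R)-2-(benzyloxy)-3-[(triethylsilyl)oxy]-3-[3,4,5-tris(benzyloxy)phenyl]propan-1-ol
Conditions: LiBH4, MeOH (1 equiv), THF, 0 °C
Reagents that add atoms: none
Why: Reductive cleavage of the N-acyl oxazolidinone by hydride attack at the exocyclic carbonyl, which releases the auxiliary and leaves both stereocentres untouched.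

Step 11
Reactants: 20 (2R,3R)-2-(benzyloxy)-3-[(triethylsilyl)oxy]-3-[3,4,5-tris(benzyloxy)phenyl]propan-1-ol
Product: 21 (2S,3R)-2-(benzyloxy)-3-[(triethylsilyl)oxy]-3-[3,4,5-tris(benzyloxy)phenyl]propanal
Conditions: Dess–Martin periodinane, CH2Cl2, 0 °C to rt; used at once
Reagents that add atoms: none
Why: Dess–Martin oxidation gives the α-alkoxy aldehyde under non-basic conditions, so the α-centre should not epimerise.

Step 12
Reactants: 10 1,3-bis(benzyloxy)-5-fluorobenzene; 21 (2S,3R)-2-(benzyloxy)-3-[(triethylsilyl)oxy]-3-[3,4,5-tris(benzyloxy)phenyl]propanal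
Product: 24 (1RS,2R,3R)-2-(benzyloxy)-1-[2,4-bis(benzyloxy)-6-fluorophenyl]-3-[(triethylsilyl)oxy]-3-[3,4,5-tris(benzyloxy)phenyl]propyl acetate, via aryllithium 22 (not isolated), via lithium alkoxide 23 (not isolated)
Conditions: 10 (1.1 equiv), nBuLi (1.05 equiv), THF, −78 °C, 1 h; 21, −78 °C; then Ac2O (3 equiv), −78 to −20 °C
Reagents that add atoms: acetic anhydride, CC(=O)OC(C)=O
Why: Directed ortho-lithiation at the C–H flanked by fluorine and benzyloxy, 1,2-addition to the aldehyde and O-acetylation in the flask; the new carbinol centre (future C4) forms as a mixture, which is accepted because step 13 makes it planar.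

Step 13
Reactants: 24 open-chain acetate (both C1 epimers); 8 lower dimer
Product: 27 benzyl-protected trimer (3,5,7,3',4',5'-hexa-O-benzyl-epigallocatechin)-(4β→8)-(octa-O-benzyl-epigallocatechin 3-O-gallate)-(4β→8)-(5,7,3',4'-tetra-O-benzyl-epicatechin), via open-chain C4 cation 25 (not isolated), via flavan-4-yl cation 26 (not isolated)
Conditions: 24, 2,6-di-tert-butyl-4-methylpyridine (2.5 equiv), 4 Å molecular sieves, CH2Cl2; TMSOTf (1.0 equiv), −78 to −30 °C; recool to −78 °C, then 8 (1.3 equiv), −78 to −40 °C; aq. NaHCO3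
Reagents that add atoms: none
Why: Proposed new method: TMSOTf ionises the C4 acetate of both epimers of 24 to one planar benzylic cation 25 (stabilised by the C5 and C7 benzyloxy groups) whose positive charge at the ortho carbon C8a makes the C–F carbon electrophilic, so the C2 silyl ether oxygen adds there and fluoride leaves on silicon as Et3SiF, closing ring C as the flavan-4-yl cation 26, which is then alkylated by C8 of the top unit of dimer 8. The closest known reaction types are the carbenium-activated intramolecular SNAr that closes xanthenium rings in ortho-substituted triarylmethyl cations, the alkoxide/aryl fluoride SNAr ring closure of fluoroarene precursors of catechins, and the Lewis-acid Friedel–Crafts coupling of flavan C4 cations. Ring C closes by 6-exo-trig addition of O1 to C8a followed by loss of fluoride (addition–elimination at an aryl carbon), so the C2–O bond is never broken and C2 and C3 keep the configuration set in step 8. The only new stereocentre, C4, is set by substrate control, because C8 of 8 should attack the half-chair cation 26 anti to the pseudo-axial 3-benzyloxy group to give the 3,4-trans (4β) bond, and since C4 is planar in 25 and 26 the epimer mixture converges on one product. The step needs ring closure before C–C bond formation, ipso attack at C8a and not at C5, and C8 selectivity in 8; these are secured by forming the cation in the absence of 8 and adding 8 only afterwards, by fluorine being both the smaller ortho group (the side chain turns to its side) and the better leaving group with a silicon–fluorine sink, and by the known preference of benzylated flavan oligomers to react at the free C8 of the upper unit.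

Step 14
Reactants: 2 5,7,3',4',5'-penta-O-benzyl-(−)-epigallocatechin
Product: 28 8-bromo-5,7,3',4',5'-penta-O-benzyl-(−)-epigallocatechin
Conditions: NBS (1.0 equiv), CH2Cl2, −40 to 0 °C
Reagents that add atoms: N-bromosuccinimide, O=C1CCC(=O)N1Br
Why: Electrophilic aromatic bromination at C8, the most reactive site of ring A in 5,7-dibenzyloxyflavans, gives a cap that blocks self-condensation and further chain growth at the top unit.

Step 15
Reactants: 28 8-bromo-5,7,3',4',5'-penta-O-benzyl-(−)-epigallocatechin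
Product: 29 8-bromo-4β-(2-ethoxyethoxy)-5,7,3',4',5'-penta-O-benzyl-(−)-epigallocatechin
Conditions: DDQ (2 equiv), EtOCH2CH2OH (5 equiv), CH2Cl2, rt
Reagents that add atoms: 2-ethoxyethanol, CCOCCO
Why: DDQ oxidative benzylic etherification at C4 as in step 3, with the alcohol entering trans to the 3-OH.

Step 16
Reactants: 29 8-bromo-4β-(2-ethoxyethoxy)-5,7,3',4',5'-penta-O-benzyl-(−)-epigallocatechin; 27 benzyl-protected trimer
Product: 30 benzyl-protected tetramer
Conditions: 29 (1.5 equiv), TMSOTf (0.2 equiv), 4 Å molecular sieves, CH2Cl2, −78 to −40 °C; Et3N quench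
Reagents that add atoms: none
Why: Friedel–Crafts interflavan coupling in which ionisation at C4 of 29 is followed by attack of the only unsubstituted C8 of 27 (top unit) anti to the pseudo-axial 3-OH, which should give the 4β bond, while the C8 bromine of 29 prevents self-condensation and over-extension.

Step 17
Reactants: 30 benzyl-protected tetramer
Product: 31 CNP0305998.1
Conditions: H2 (1 atm), Pd(OH)2/C, THF/MeOH/H2O, rt; Sephadex LH-20, freeze-drying under argon
Reagents that add atoms: none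
Why: Catalytic hydrogenolysis should remove all 23 benzyl ethers and the aryl bromide in one operation, while the gallate ester, the pyran rings and the interflavan bonds are expected to survive, so no stereocentre is touched.

**Compound list**

1 | (−)-epigallocatechin | O[C@@H]1Cc2c(O)cc(O)cc2O[C@@H]1c1cc(O)c(O)c(O)c1 | starting material
2 | 5,7,3',4',5'-penta-O-benzyl-(−)-epigallocatechin | O[C@@H]1Cc2c(OCc9ccccc9)cc(OCc9ccccc9)cc2O[C@@H]1c1cc(OCc9ccccc9)c(OCc9ccccc9)c(OCc9ccccc9)c1 | intermediate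
3 | 3,4,5-tris(benzyloxy)benzoic acid | OC(=O)c1cc(OCc9ccccc9)c(OCc9ccccc9)c(OCc9ccccc9)c1 | starting material
4 | 5,7,3',4',5'-penta-O-benzyl-(−)-epigallocatechin 3-O-[3,4,5-tris(benzyloxy)benzoate] | O=C(O[C@@H]1Cc2c(OCc9ccccc9)cc(OCc9ccccc9)cc2O[C@@H]1c1cc(OCc9ccccc9)c(OCc9ccccc9)c(OCc9ccccc9)c1)c1cc(OCc9ccccc9)c(OCc9ccccc9)c(OCc9ccccc9)c1 | intermediate
5 | 4β-(2-ethoxyethoxy) derivative of 4 (2R,3R,4S) | O=C(O[C@@H]1[C@@H](OCCOCC)c2c(OCc9ccccc9)cc(OCc9ccccc9)cc2O[C@@H]1c1cc(OCc9ccccc9)c(OCc9ccccc9)c(OCc9ccccc9)c1)c1cc(OCc9ccccc9)c(OCc9ccccc9)c(OCc9ccccc9)c1 | intermediate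
6 | (−)-epicatechin | O[C@@H]1Cc2c(O)cc(O)cc2O[C@@H]1c1ccc(O)c(O)c1 | starting material
7 | 5,7,3',4'-tetra-O-benzyl-(−)-epicatechin | O[C@@H]1Cc2c(OCc9ccccc9)cc(OCc9ccccc9)cc2O[C@@H]1c1ccc(OCc9ccccc9)c(OCc9ccccc9)c1 | intermediate
8 | lower dimer: (octa-O-benzyl-epigallocatechin 3-O-gallate)-(4β→8)-(5,7,3',4'-tetra-O-benzyl-epicatechin), 3-OH of the bottom unit free | O=C(O[C@@H]1[C@@H](c2c(OCc9ccccc9)cc(OCc9ccccc9)c3c2O[C@H](c2ccc(OCc9ccccc9)c(OCc9ccccc9)c2)[C@H](O)C3)c2c(OCc9ccccc9)cc(OCc9ccccc9)cc2O[C@@H]1c1cc(OCc9ccccc9)c(OCc9ccccc9)c(OCc9ccccc9)c1)c1cc(OCc9ccccc9)c(OCc9ccccc9)c(OCc9ccccc9)c1 | intermediate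
9 | 1,3,5-trifluorobenzene | Fc1cc(F)cc(F)c1 | starting material
10 | 1,3-bis(benzyloxy)-5-fluorobenzene | Fc1cc(OCc2ccccc2)cc(OCc2ccccc2)c1 | intermediate
11 | (S)-4-benzyl-1,3-oxazolidin-2-one | O=C1N[C@@H](Cc2ccccc2)CO1 | starting material
12 | (benzyloxy)acetyl chloride | ClC(=O)COCc1ccccc1 | starting material
13 | N-lithio derivative of 11 (not isolated) | [Li]N1[C@@H](Cc2ccccc2)COC1=O | intermediate
14 | (S)-4-benzyl-3-[(benzyloxy)acetyl]-1,3-oxazolidin-2-one | O=C(COCc1ccccc1)N1[C@@H](Cc2ccccc2)COC1=O | intermediate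
15 | 3,4,5-tris(benzyloxy)benzaldehyde | O=Cc1cc(OCc9ccccc9)c(OCc9ccccc9)c(OCc9ccccc9)c1 | starting material
16 | (Z)-dibutylboron enolate of 14 (not isolated) | CCCCB(CCCC)O/C(=C\OCc1ccccc1)N1[C@@H](Cc2ccccc2)COC1=O | intermediate
17 | dibutylboron aldolate of 18 (not isolated) | CCCCB(CCCC)O[C@H](c1cc(OCc9ccccc9)c(OCc9ccccc9)c(OCc9ccccc9)c1)[C@H](OCc9ccccc9)C(=O)N1[C@@H](Cc2ccccc2)COC1=O | intermediate
18 | (4S)-4-benzyl-3-{(2S,3R)-2-(benzyloxy)-3-hydroxy-3-[3,4,5-tris(benzyloxy)phenyl]propanoyl}-1,3-oxazolidin-2-one | O[C@H](c1cc(OCc9ccccc9)c(OCc9ccccc9)c(OCc9ccccc9)c1)[C@H](OCc9ccccc9)C(=O)N1[C@@H](Cc2ccccc2)COC1=O | intermediate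
19 | (4S)-4-benzyl-3-{(2S,3R)-2-(benzyloxy)-3-[(triethylsilyl)oxy]-3-[3,4,5-tris(benzyloxy)phenyl]propanoyl}-1,3-oxazolidin-2-one | CC[Si](CC)(CC)O[C@H](c1cc(OCc9ccccc9)c(OCc9ccccc9)c(OCc9ccccc9)c1)[C@H](OCc9ccccc9)C(=O)N1[C@@H](Cc2ccccc2)COC1=O | intermediate
20 | (2R,3R)-2-(benzyloxy)-3-[(triethylsilyl)oxy]-3-[3,4,5-tris(benzyloxy)phenyl]propan-1-ol | CC[Si](CC)(CC)O[C@H](c1cc(OCc9ccccc9)c(OCc9ccccc9)c(OCc9ccccc9)c1)[C@H](OCc9ccccc9)CO | intermediate
21 | (2S,3R)-2-(benzyloxy)-3-[(triethylsilyl)oxy]-3-[3,4,5-tris(benzyloxy)phenyl]propanal | CC[Si](CC)(CC)O[C@H](c1cc(OCc9ccccc9)c(OCc9ccccc9)c(OCc9ccccc9)c1)[C@H](OCc9ccccc9)C=O | intermediate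
22 | [2,4-bis(benzyloxy)-6-fluorophenyl]lithium (not isolated) | [Li]c1c(F)cc(OCc2ccccc2)cc1OCc1ccccc1 | intermediate
23 | lithium alkoxide from 22 and 21, both C1 epimers (not isolated) | [Li]OC(c1c(F)cc(OCc9ccccc9)cc1OCc9ccccc9)[C@@H](OCc9ccccc9)[C@H](O[Si](CC)(CC)CC)c1cc(OCc9ccccc9)c(OCc9ccccc9)c(OCc9ccccc9)c1 | intermediate
24 | (1RS,2R,3R)-2-(benzyloxy)-1-[2,4-bis(benzyloxy)-6-fluorophenyl]-3-[(triethylsilyl)oxy]-3-[3,4,5-tris(benzyloxy)phenyl]propyl acetate | CC(=O)OC(c1c(F)cc(OCc9ccccc9)cc1OCc9ccccc9)[C@@H](OCc9ccccc9)[C@H](O[Si](CC)(CC)CC)c1cc(OCc9ccccc9)c(OCc9ccccc9)c(OCc9ccccc9)c1 | intermediate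
25 | open-chain C4 benzylic cation from 24, as triflate (not isolated) | [CH+](c1c(F)cc(OCc9ccccc9)cc1OCc9ccccc9)[C@@H](OCc9ccccc9)[C@H](O[Si](CC)(CC)CC)c1cc(OCc9ccccc9)c(OCc9ccccc9)c(OCc9ccccc9)c1.[O-]S(=O)(=O)C(F)(F)F | intermediate
26 | (2R,3R)-3,5,7-tris(benzyloxy)-2-[3,4,5-tris(benzyloxy)phenyl]chroman-4-ylium triflate, the flavan-4-yl cation (not isolated) | [CH+]1c2c(OCc9ccccc9)cc(OCc9ccccc9)cc2O[C@H](c2cc(OCc9ccccc9)c(OCc9ccccc9)c(OCc9ccccc9)c2)[C@@H]1OCc9ccccc9.[O-]S(=O)(=O)C(F)(F)F | intermediate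
27 | benzyl-protected trimer: (3,5,7,3',4',5'-hexa-O-benzyl-epigallocatechin)-(4β→8)-(octa-O-benzyl-epigallocatechin 3-O-gallate)-(4β→8)-(5,7,3',4'-tetra-O-benzyl-epicatechin) | O=C(O[C@@H]1[C@@H](c2c(OCc9ccccc9)cc(OCc9ccccc9)c3c2O[C@H](c2ccc(OCc9ccccc9)c(OCc9ccccc9)c2)[C@H](O)C3)c2c(OCc9ccccc9)cc(OCc9ccccc9)c([C@H]3c4c(OCc9ccccc9)cc(OCc9ccccc9)cc4O[C@H](c4cc(OCc9ccccc9)c(OCc9ccccc9)c(OCc9ccccc9)c4)[C@@H]3OCc9ccccc9)c2O[C@@H]1c1cc(OCc9ccccc9)c(OCc9ccccc9)c(OCc9ccccc9)c1)c1cc(OCc9ccccc9)c(OCc9ccccc9)c(OCc9ccccc9)c1 | intermediate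
28 | 8-bromo-5,7,3',4',5'-penta-O-benzyl-(−)-epigallocatechin | O[C@@H]1Cc2c(OCc9ccccc9)cc(OCc9ccccc9)c(Br)c2O[C@@H]1c1cc(OCc9ccccc9)c(OCc9ccccc9)c(OCc9ccccc9)c1 | intermediate
29 | 8-bromo-4β-(2-ethoxyethoxy)-5,7,3',4',5'-penta-O-benzyl-(−)-epigallocatechin | O[C@@H]1[C@@H](OCCOCC)c2c(OCc9ccccc9)cc(OCc9ccccc9)c(Br)c2O[C@@H]1c1cc(OCc9ccccc9)c(OCc9ccccc9)c(OCc9ccccc9)c1 | intermediate
30 | benzyl-protected tetramer | O=C(O[C@@H]1[C@@H](c2c(OCc9ccccc9)cc(OCc9ccccc9)c3c2O[C@H](c2ccc(OCc9ccccc9)c(OCc9ccccc9)c2)[C@H](O)C3)c2c(OCc9ccccc9)cc(OCc9ccccc9)c([C@H]3c4c(OCc9ccccc9)cc(OCc9ccccc9)c([C@H]5c6c(OCc9ccccc9)cc(OCc9ccccc9)c(Br)c6O[C@H](c6cc(OCc9ccccc9)c(OCc9ccccc9)c(OCc9ccccc9)c6)[C@@H]5O)c4O[C@H](c4cc(OCc9ccccc9)c(OCc9ccccc9)c(OCc9ccccc9)c4)[C@@H]3OCc9ccccc9)c2O[C@@H]1c1cc(OCc9ccccc9)c(OCc9ccccc9)c(OCc9ccccc9)c1)c1cc(OCc9ccccc9)c(OCc9ccccc9)c(OCc9ccccc9)c1 | intermediate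
31 | CNP0305998.1 | O=C(O[C@@H]1[C@@H](c2c(O)cc(O)c3c2O[C@H](c2ccc(O)c(O)c2)[C@H](O)C3)c2c(O)cc(O)c([C@H]3c4c(O)cc(O)c([C@H]5c6c(O)cc(O)cc6O[C@H](c6cc(O)c(O)c(O)c6)[C@@H]5O)c4O[C@H](c4cc(O)c(O)c(O)c4)[C@@H]3O)c2O[C@@H]1c1cc(O)c(O)c(O)c1)c1cc(O)c(O)c(O)c1 | target

**Step count and risks**

Total step count: 17. Longest linear sequence: 9 steps (steps 7, 8, 9, 10, 11, 12, 13, 16, 17).

Steps most likely to fail:

Step 13 (proposed new method). What may go wrong: the open-chain cation may be consumed by Friedel–Crafts closure onto ring B or by proton loss at C3 before O1 reaches C8a, or the silyl ether oxygen may add too slowly. The fallback uses only known reactions, sets out from 24 and comes back at 27. Ionic hydrogenation (Et3SiH, BF3·OEt2, CH2Cl2, −78 °C) removes the C4 acetate to give the 4-deoxy silyl ether F1. Bu4NF (THF, 0 °C) frees the C2 hydroxyl to give the fluoroarene alcohol F2. KH (THF/DMF, 0 °C to rt) closes ring C by alkoxide SNAr on the fluoroarene with retention at C2 to give 3,5,7,3',4',5'-hexa-O-benzyl-(−)-epigallocatechin F3. DDQ and 2-ethoxyethanol (CH2Cl2, rt) give its 4β-(2-ethoxyethoxy) ether F4. TMSOTf-catalysed coupling of F4 with 8 (CH2Cl2, −78 °C) then gives 27.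

Step 12. What may go wrong: deprotonation at the wrong site (between the two benzyloxy groups or at a benzylic CH2), loss of LiF to an aryne, enolisation of the aldehyde, or migration of the silyl group to the new alkoxide before acetylation. The fallback sets out from 10 and comes back at 24. NBS (MeCN, 0 °C) should brominate ortho to fluorine and para to a benzyloxy group to give 1,5-bis(benzyloxy)-2-bromo-3-fluorobenzene F5. Bromine–magnesium exchange with iPrMgCl·LiCl (THF, −20 °C) gives the less basic arylmagnesium chloride F6. Addition of F6 to 21 gives the magnesium alkoxide F7, which is acetylated in the same flask with Ac2O to give 24.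

Step 17. What may go wrong: incomplete hydrogenolysis of the many benzyl ethers, and cleavage of the acid-labile interflavan bonds by the HBr that the aryl bromide releases. The fallback sets out from 30 and comes back at 31. Radical hydrodebromination (Bu3SnH, AIBN, toluene, 80 °C) first gives the bromine-free benzyl-protected tetramer F8, which is then hydrogenolysed under acid-free conditions (H2, Pd(OH)2/C, THF/MeOH/H2O, rt) to 31.

Further compounds
F1 | step 13 | triethyl{(1R,2R)-2-(benzyloxy)-3-[2,4-bis(benzyloxy)-6-fluorophenyl]-1-[3,4,5-tris(benzyloxy)phenyl]propoxy}silane | C(c1c(F)cc(OCc9ccccc9)cc1OCc9ccccc9)[C@@H](OCc9ccccc9)[C@H](O[Si](CC)(CC)CC)c1cc(OCc9ccccc9)c(OCc9ccccc9)c(OCc9ccccc9)c1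
F2 | step 13 | (1R,2R)-2-(benzyloxy)-3-[2,4-bis(benzyloxy)-6-fluorophenyl]-1-[3,4,5-tris(benzyloxy)phenyl]propan-1-ol | C(c1c(F)cc(OCc9ccccc9)cc1OCc9ccccc9)[C@@H](OCc9ccccc9)[C@H](O)c1cc(OCc9ccccc9)c(OCc9ccccc9)c(OCc9ccccc9)c1
F3 | step 13 | 3,5,7,3',4',5'-hexa-O-benzyl-(−)-epigallocatechin | C1c2c(OCc9ccccc9)cc(OCc9ccccc9)cc2O[C@H](c2cc(OCc9ccccc9)c(OCc9ccccc9)c(OCc9ccccc9)c2)[C@@H]1OCc9ccccc9
F4 | step 13 | 4β-(2-ethoxyethoxy)-3,5,7,3',4',5'-hexa-O-benzyl-(−)-epigallocatechin | CCOCCO[C@H]1c2c(OCc9ccccc9)cc(OCc9ccccc9)cc2O[C@H](c2cc(OCc9ccccc9)c(OCc9ccccc9)c(OCc9ccccc9)c2)[C@@H]1OCc9ccccc9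
F5 | step 12 | 1,5-bis(benzyloxy)-2-bromo-3-fluorobenzene | Brc1c(F)cc(OCc2ccccc2)cc1OCc1ccccc1
F6 | step 12 | [2,4-bis(benzyloxy)-6-fluorophenyl]magnesium chloride | Cl[Mg]c1c(F)cc(OCc2ccccc2)cc1OCc1ccccc1
F7 | step 12 | chloromagnesium alkoxide from F6 and 21, both C1 epimers | Cl[Mg]OC(c1c(F)cc(OCc9ccccc9)cc1OCc9ccccc9)[C@@H](OCc9ccccc9)[C@H](O[Si](CC)(CC)CC)c1cc(OCc9ccccc9)c(OCc9ccccc9)c(OCc9ccccc9)c1
F8 | step 17 | bromine-free benzyl-protected tetramer (30 with H in place of Br at C8 of the top unit) | O=C(O[C@@H]1[C@@H](c2c(OCc9ccccc9)cc(OCc9ccccc9)c3c2O[C@H](c2ccc(OCc9ccccc9)c(OCc9ccccc9)c2)[C@H](O)C3)c2c(OCc9ccccc9)cc(OCc9ccccc9)c([C@H]3c4c(OCc9ccccc9)cc(OCc9ccccc9)c([C@H]5c6c(OCc9ccccc9)cc(OCc9ccccc9)cc6O[C@H](c6cc(OCc9ccccc9)c(OCc9ccccc9)c(OCc9ccccc9)c6)[C@@H]5O)c4O[C@H](c4cc(OCc9ccccc9)c(OCc9ccccc9)c(OCc9ccccc9)c4)[C@@H]3OCc9ccccc9)c2O[C@@H]1c1cc(OCc9ccccc9)c(OCc9ccccc9)c(OCc9ccccc9)c1)c1cc(OCc9ccccc9)c(OCc9ccccc9)c(OCc9ccccc9)c1
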